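**Assumption:** the SMILES carries no axial descriptor and the molecule has no stereocentre, so the target is taken as the configurationally unspecified (racemic) biaryl and no stereocontrol is planned. Compounds 1 and 5 are taken as catalogue chemicals.

## Structural features

The target is a constitutionally symmetrical dimer of 2-acetyl-3-methylnaphthalene-1,6,8-triol. Each half is numbered C1 (OH), C2 (acetyl), C3 (methyl), C4, C4a, C5 to C8 (OH on C6 and C8) and C8a; ring B holds C1 to C4, ring A holds C5 to C8, and the second half takes primes. The halves are joined only by the C4–C4' biaryl bond, flanked by the C3 and C3' methyl groups and the peri hydrogens on C5 and C5', so it is a tetra-ortho-substituted axis of the 1,1'-binaphthyl type and the only stereogenic element. Ring B is fully substituted, with the C1 hydroxyl chelated to the C2 acetyl carbonyl and peri to the C8 hydroxyl. Ring A is a resorcinol ring whose C5 and C7 positions are strongly nucleophilic. The fragile groups are six free phenols on electron-rich naphthalenes (air oxidation, above all in base) and two enolisable ortho-hydroxyaryl methyl ketones. The real difficulty is the regiodefined formation of the crowded C4–C4' bond between rings that offer more reactive positions elsewhere, together with the pentasubstituted ring B on each side of it. The key step exploits the fact that C4–C4a–C8a–C1 of each half is the methyl carbon, two ring carbons and the carboxyl carbon of an orsellinate: C4 and C4' are therefore two benzylic carbons, the axis is the aromatised form of the CH2–CH2 bond of a bibenzyl, and C2/C3 with acetyl and methyl are the central carbons of an acetylacetone unit.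

## Logic of the disconnections

**9 to 8.** The four O–CH3 bonds on C6, C6', C8 and C8' are cut (functional group interconversion). Free phenols cannot pass through the strongly basic ring construction, and methyl ethers come with the commercial starting material, so no protection step is spent. The demand on the forward step is a global ether cleavage that leaves the two acetyl groups and the electron-rich rings intact.

**8 to 4 and two molecules of 5 (key disconnection).** The bonds C3–C4, C1–C2, C3'–C4' and C1'–C2' are cut, which removes both rings B. The C4–C4' bond is kept and falls back to an sp3–sp3 bond. In one sentence: both rings B are built at once by a twofold Michael–Claisen benzannulation of the bis-benzylic dianion of 4 with 5, and the ethane bond of 4 becomes the biaryl axis. The gain is the step from a tetra-ortho-substituted binaphthyl with two pentasubstituted rings to a flexible diarylethane and a five-carbon enone. Polarity alone places every ring B substituent: the benzylic carbon can only become C4 and the ester carbon only C1. The forward step must achieve double lateral deprotonation to 6, conjugate addition of a secondary benzylic anion to the β,β-disubstituted 5, Claisen closure to 7 and twofold loss of methanol.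

**4 to two molecules of 1.** The C4–C4' bond is cut at the stage where it is a primary benzylic sp3–sp3 bond. This is the symmetry cut, made where the bond is unhindered and where only the benzylic carbon can react. The forward step must convert half of the lateral anion 2 into the electrophile 3 and join the two, without Claisen self-condensation of 2 with 1.

## Other disconnections considered

**Alternative 1:** the first idea is to cut C4–C4' at the aromatic stage. The forward key step would be an oxidative para,para-dehydrodimerisation of the monomeric naphthol A1 (2-acetyl-6,8-dimethoxy-3-methylnaphthalen-1-ol, from 1 and 5), or a reductive coupling of its 4-halo derivative, to give 8. The step count equals that of the chosen plan, so the ground for preference is mechanistic. The C1 hydroxyl of A1 is tied up in a hydrogen bond to the acetyl group, which raises the oxidation potential, while the dimethoxylated ring A is the most electron-rich part and offers C5 and C7 as competing sites. The bond-forming event itself would have to create the tetra-ortho-substituted axis, and oxygenation at C4 to a 1,4-quinone is an expected side path. The chosen plan makes the same bond as an unhindered SN2 bond where only one carbon is nucleophilic.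

**Alternative 2:** cut C4–C4a and C2–C3 in both halves, with the central sp–sp bond of a 1,3-diyne as the future axis. The forward key step would be a twofold oxidative C–H activation and alkyne annulation of the aryl diketone A2 (1-(2,4-dimethoxyphenyl)butane-1,3-dione) with the diyne A3 (hexa-2,4-diyne), using [Cp*RhCl2]2 (trivalent rhodium) and Cu(OAc)2. Migratory insertion of a 1,3-diyne is expected to place the alkynyl-bearing carbon on the metal and the methyl-bearing carbon on the arene. The diyne carbons that carry the central bond would then become C3 and C3', and the product would be the regioisomer A4 (3,3'-linked, methyl on C4) and not 8. The mechanism therefore works against the required constitution, whereas in the chosen plan the regiochemistry cannot be other than the desired one.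

**Alternative 3:** cut C2–C3 and C2'–C3' in a biomimetic manner. The forward key step would be a twofold intramolecular aldol condensation (Knoevenagel type) of the bis-tetraketone A5, 3,4-bis[3,5-dimethoxy-2-(3-oxobutanoyl)phenyl]hexane-2,5-dione, whose active methylene carbons would attack the two methyl ketone carbonyls, followed by dehydration and enolisation to 8. A5 contains a hexane-2,5-dione unit, which is expected to close to a furan under acid and to a cyclopentenone under base in competition with the desired six-membered closures. A5 is also a multi-step target with eight ketone carbonyls to be carried unmasked or masked. The chosen plan needs only two ester groups and brings the remaining carbons in at the moment of ring closure.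

Key step: step 2

## Steps

**Step 1**
Reactants: 1 methyl 2,4-dimethoxy-6-methylbenzoate (two molecules)
Product: 4 dimethyl 2,2'-(ethane-1,2-diyl)bis(4,6-dimethoxybenzoate), via lateral lithio species 2 (not isolated), via benzylic iodide 3 (not isolated)
Conditions: LiN(iPr)2 (commercial solution, 1.05 equiv), THF, −78 °C; then I2 (0.5 equiv) in THF, −78 °C to 0 °C
Reagents that add atoms: none
Why: Lateral lithiation of the ortho-toluate gives the benzylic anion 2, stabilised as an ester dienolate; iodine converts half of it into the benzylic iodide 3, which alkylates the remaining 2 in an SN2 reaction (oxidative homocoupling of an enolate-type anion with iodine). The ester flanked by two ortho substituents resists Claisen self-condensation at −78 °C.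

**Step 2**
Reactants: 4 dimethyl 2,2'-(ethane-1,2-diyl)bis(4,6-dimethoxybenzoate); 5 (E)-4-methoxypent-3-en-2-one (two molecules react, 3 equiv used)
Product: 8 1,1'-(4,4'-dihydroxy-5,5',7,7'-tetramethoxy-2,2'-dimethyl-[1,1'-binaphthalene]-3,3'-diyl)di(ethan-1-one), via dilithio dianion 6 (not isolated), via twofold Michael-Claisen adduct 7 (not isolated)
Conditions: 4 added to LiN(iPr)2 (2.5 equiv), THF, −78 °C; then 5, −78 °C to 23 °C; 1 M HCl quench
Reagents that add atoms: none
Why: This is a Staunton–Weinreb-type Michael–Claisen (Dieckmann) benzannulation run twofold: inverse addition of 4 to excess base deprotonates both benzylic CH2 groups, each acidified by its ortho ester, to the conjugated bis-dienolate 6, in which both esters are masked as enolates so that a five-membered Claisen acylation across the ethane bridge cannot compete. Each benzylic carbon (future C4/C4') adds in conjugate fashion to the β-carbon of the vinylogous ester 5 (future C3/C3'), and the resulting ketone enolate carbon (future C2/C2') acylates the neighbouring aryl ester carbonyl (future C1/C1') with loss of methoxide, a 6-(enolendo)-exo-trig closure for each ring B, to give 7. E1cB loss of methanol from C3/C3' and enolisation through the C4–H/C4'–H protons then aromatise both rings, and the energy of two new arene rings should drive the crowded sequence forward. The closest known reaction type is the annulation of lithiated ortho-toluates with β-alkoxy enones and pyranones to 1-naphthols, and secondary lateral anions of ortho-alkyl benzoates are established partners in Michael–Claisen cyclisations. Regiochemistry is fixed by polarity: acetyl must land on C2, methyl on C3, and the C1 hydroxyl peri to the C8 methoxy group. The stereocentres formed at C3, C4, C3' and C4' in 7 are all erased on aromatisation, and the C4–C4' axis arises as the racemate, so no control element is needed. The selectivity required is conjugate addition over proton abstraction from the two methyl groups of 5 and over 1,2-addition; the soft, delocalised dienolate and the low temperature favour it, and the excess of 5 covers loss to enolisation.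

**Step 3**
Reactants: 8 1,1'-(4,4'-dihydroxy-5,5',7,7'-tetramethoxy-2,2'-dimethyl-[1,1'-binaphthalene]-3,3'-diyl)di(ethan-1-one)
Product: 9 1,1'-(4,4',5,5',7,7'-hexahydroxy-2,2'-dimethyl-[1,1'-binaphthalene]-3,3'-diyl)di(ethan-1-one) (target)
Conditions: BBr3 (12 equiv), CH2Cl2, −78 °C to 23 °C, argon; then H2O, 0 °C
Reagents that add atoms: none
Why: Lewis acid-mediated cleavage of aryl methyl ethers, in which bromide attacks the O-methyl carbon of each ether–boron adduct in an SN2 reaction; the peri C8 and C8' ethers should go first through chelation with the boron-bound C1 oxygen, and the aryl ketones and the biaryl bond are inert. Hydrolysis of the aryl borates on work-up should release the hexaphenol.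

## Compound list

1 | methyl 2,4-dimethoxy-6-methylbenzoate | COC(=O)c1c(C)cc(OC)cc1OC | starting material
2 | methyl 2-(lithiomethyl)-4,6-dimethoxybenzoate (lateral lithio species, ester dienolate) | COC(=O)c1c(C[Li])cc(OC)cc1OC | intermediate
3 | methyl 2-(iodomethyl)-4,6-dimethoxybenzoate | COC(=O)c1c(CI)cc(OC)cc1OC | intermediate
4 | dimethyl 2,2'-(ethane-1,2-diyl)bis(4,6-dimethoxybenzoate) | COC(=O)c1c(CCc2cc(OC)cc(OC)c2C(=O)OC)cc(OC)cc1OC | intermediate
5 | (E)-4-methoxypent-3-en-2-one | CC(=O)/C=C(\C)OC | starting material
6 | dimethyl 2,2'-(1,2-dilithioethane-1,2-diyl)bis(4,6-dimethoxybenzoate) (conjugated bis-dienolate, configuration undefined) | COC(=O)c1c(C([Li])C([Li])c2cc(OC)cc(OC)c2C(=O)OC)cc(OC)cc1OC | intermediate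
7 | 3,3'-diacetyl-2,2',5,5',7,7'-hexamethoxy-2,2'-dimethyl-2,2',3,3'-tetrahydro-[1,1'-binaphthalene]-4,4'(1H,1'H)-dione (mixture of diastereomers, present as its bis-lithium enolate) | CC(=O)C1C(=O)c2c(OC)cc(OC)cc2C(C2c3cc(OC)cc(OC)c3C(=O)C(C(C)=O)C2(C)OC)C1(C)OC | intermediate
8 | 1,1'-(4,4'-dihydroxy-5,5',7,7'-tetramethoxy-2,2'-dimethyl-[1,1'-binaphthalene]-3,3'-diyl)di(ethan-1-one) (racemic axis) | CC(=O)c1c(C)c(-c2c(C)c(C(C)=O)c(O)c3c(OC)cc(OC)cc23)c2cc(OC)cc(OC)c2c1O | intermediate
9 | 1,1'-(4,4',5,5',7,7'-hexahydroxy-2,2'-dimethyl-[1,1'-binaphthalene]-3,3'-diyl)di(ethan-1-one) (racemic axis) | CC(=O)c1c(C)c(-c2c(C)c(C(C)=O)c(O)c3c(O)cc(O)cc23)c2cc(O)cc(O)c2c1O | target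

## Step count and risk

Total step count: 3. Longest linear sequence: 3 steps (1 to 4 to 8 to 9).

**Step 2 (key step).** The most likely failure is proton transfer from the two methyl groups of 5 to the hindered secondary benzylic anion, faster than conjugate addition, which would stop the sequence after no or one annulation. Once one anionic site has been quenched, intramolecular Claisen acylation of the remaining mono-anion onto the ester of the other ring becomes possible. The second conjugate addition has to take place next to the newly built, crowded half and may be slow, and the conjugated dianion is easily oxidised to the stilbene by traces of oxygen.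
Fallback, from 1, returning to the route at 8: the lateral anion of 1 (LiN(iPr)2, THF, −78 °C) is annulated with 5 in the ordinary single Michael–Claisen manner, where the anion is primary and unhindered, to give 1-(1-hydroxy-6,8-dimethoxy-3-methylnaphthalen-2-yl)ethan-1-one F1. F1 is then dehydrodimerised para to the C1 hydroxyl (FeCl3 in acetonitrile, or anodic oxidation at graphite in hexafluoroisopropanol) to give 8, which enters step 3.

**Step 1.** Claisen self-condensation of 2 with 1 that has not yet been deprotonated would consume material. Proton transfer from the product 4 to 2 followed by iodination and elimination would over-oxidise the bridge to the stilbene, and iodination of the electron-rich ring is a further loss.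
Fallback, from 1, returning at 4: lithio species 2 is added to an excess of hexachloroethane at −78 °C to give methyl 2-(chloromethyl)-4,6-dimethoxybenzoate F2, which is isolated. A second portion of 2 is then alkylated with F2 (THF, −78 °C) to give 4, so that the C–C bond forms with no oxidant in the flask.

**Step 3.** Ether cleavage may stop before the C6 and C6' methoxy groups have reacted, since they lack chelation assistance. Forcing the reaction exposes the electron-rich hexaphenol to HBr and, on work-up, to air oxidation.
Fallback, from 4, returning at 9: the four aryl methyl ethers are cleaved on the robust diarylethane (BBr3, CH2Cl2, 0 °C; the hindered methyl esters should survive) to give dimethyl 2,2'-(ethane-1,2-diyl)bis(4,6-dihydroxybenzoate) F3. NaH and MOMCl in DMF give dimethyl 2,2'-(ethane-1,2-diyl)bis[4,6-bis(methoxymethoxy)benzoate] F4. The twofold annulation with 5 under the conditions of step 2 gives 1,1'-[4,4'-dihydroxy-5,5',7,7'-tetrakis(methoxymethoxy)-2,2'-dimethyl-[1,1'-binaphthalene]-3,3'-diyl]di(ethan-1-one) F5, and HCl in methanol at 40 °C then releases 9 under mild conditions.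

## Further compounds

F1 | step 2 | 1-(1-hydroxy-6,8-dimethoxy-3-methylnaphthalen-2-yl)ethan-1-one | CC(=O)c1c(C)cc2cc(OC)cc(OC)c2c1O
F2 | step 1 | methyl 2-(chloromethyl)-4,6-dimethoxybenzoate | COC(=O)c1c(CCl)cc(OC)cc1OC
F3 | step 3 | dimethyl 2,2'-(ethane-1,2-diyl)bis(4,6-dihydroxybenzoate) | COC(=O)c1c(CCc2cc(O)cc(O)c2C(=O)OC)cc(O)cc1O
F4 | step 3 | dimethyl 2,2'-(ethane-1,2-diyl)bis[4,6-bis(methoxymethoxy)benzoate] | COC(=O)c1c(CCc2cc(OCOC)cc(OCOC)c2C(=O)OC)cc(OCOC)cc1OCOC
F5 | step 3 | 1,1'-[4,4'-dihydroxy-5,5',7,7'-tetrakis(methoxymethoxy)-2,2'-dimethyl-[1,1'-binaphthalene]-3,3'-diyl]di(ethan-1-one) | CC(=O)c1c(C)c(-c2c(C)c(C(C)=O)c(O)c3c(OCOC)cc(OCOC)cc23)c2cc(OCOC)cc(OCOC)c2c1O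
A1 | alternative 1 | 1-(1-hydroxy-6,8-dimethoxy-3-methylnaphthalen-2-yl)ethan-1-one | CC(=O)c1c(C)cc2cc(OC)cc(OC)c2c1O
A2 | alternative 2 | 1-(2,4-dimethoxyphenyl)butane-1,3-dione | CC(=O)CC(=O)c1ccc(OC)cc1OC
A3 | alternative 2 | hexa-2,4-diyne | CC#CC#CC
A4 | alternative 2 | 1,1'-(4,4'-dihydroxy-5,5',7,7'-tetramethoxy-1,1'-dimethyl-[2,2'-binaphthalene]-3,3'-diyl)di(ethan-1-one) | CC(=O)c1c(-c2c(C)c3cc(OC)cc(OC)c3c(O)c2C(C)=O)c(C)c2cc(OC)cc(OC)c2c1O
A5 | alternative 3 | 3,4-bis[3,5-dimethoxy-2-(3-oxobutanoyl)phenyl]hexane-2,5-dione | CC(=O)CC(=O)c1c(OC)cc(OC)cc1C(C(C)=O)C(C(C)=O)c1cc(OC)cc(OC)c1C(=O)CC(C)=O
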